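## Retrosynthetic overview

1. Target 24 ⇐ two esterifications, two ketone reductions directed by the C3 hydroxyl (at C1 and C4) and a 1,6-reduction of a dienone ⇐ hydroxy dienedione 17 ⇐ silylene-bridged trienone 15.
2. 15 ⇐ α-diazoketone 13 by an intramolecular Büchner reaction: the cyclopentanone and a cyclopropane close on the arene, then 6π ring opening of the norcaradiene enlarges the benzene ring (C3a, C4–C8) by the carbene carbon C8a to the seven-membered ring.
3. Enabling feature: the seven-membered ring is a para-cresol nucleus plus one carbon (C4–O = phenol oxygen, C6–CH3 = para methyl, C3a = ipso carbon, quaternary C8a = inserted carbene carbon). The cyclopentane carries the 1,3-dioxygen pattern of a β-hydroxy ketone (C1 = diazoketone carbonyl, C3 = benzylic carbinol).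
4. 13 ⇐ acid 11 ⇐ (R)-diol 7 by phenol-directed asymmetric allylation of ketone 4 (from m-cresol and isobutyronitrile). The phenol and carbinol oxygens are tied as a di-tert-butylsilylene, a temporary ring that steers the carbenoid and is removed with fluoride.
5. Ring order: arene (bought) → dioxasiline (temporary) → cyclopentanone + cyclopropane → cycloheptatriene (ring expansion) → dioxasiline opened.

Key step: step 7

Remark on numbering: locants follow the azulene numbering of the target: C1 (OAc), C2, C3 (OH, i-Pr), C3a, C4 (anisoate), C5, C6 (CH3), C7, C8, C8a (CH3).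

Remark on the chemistry: the sense of induction of the (S,S)-allylsilane 5 with ketone 4 is assumed. If it is the opposite, the equally available (R,R)-reagent is used and nothing else changes.

## Route

Step 1
Reactants: 1 3-methylphenol; 2 2-methylpropanenitrile
Product: 4 1-(2-hydroxy-4-methylphenyl)-2-methylpropan-1-one, via ketimine 3 (not isolated)
Conditions: BCl3 (1.1 equiv), AlCl3 (1.1 equiv), ClCH2CH2Cl, 0 → 80 °C; then 2 M HCl, 80 °C
Reagents that add atoms: water, O
Why: Sugasawa ortho-acylation: the nitrile is delivered inside the phenol–boron chelate to the free ortho position para to the methyl group (the other ortho position lies between OH and CH3), and acid hydrolysis of ketimine 3 gives the ortho-hydroxyaryl ketone.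

Step 2
Reactants: 4 1-(2-hydroxy-4-methylphenyl)-2-methylpropan-1-one; 5 (3aS,7aS)-2-allyl-1,3-bis(4-bromobenzyl)-2-chlorooctahydro-1H-1,3,2-benzodiazasilole
Product: 7 2-[(3R)-3-hydroxy-2-methylhex-5-en-3-yl]-5-methylphenol, via spirosilane adduct 6 (not isolated)
Conditions: 5 (1.5 equiv), CH2Cl2, 23 °C, 24–48 h; then 1 M HCl, EtOAc
Reagents that add atoms: none
Why: Phenol-directed asymmetric allylation with a strained chiral allylchlorosilane (Leighton allylation, the method known for hindered 2′-hydroxyaryl ketones): the phenol displaces chloride on silicon, the ketone is activated on the same silicon and the allyl group is transferred through a closed chair-like transition state in which the diamine differentiates the carbonyl faces, which should set the tertiary carbinol as R.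

Step 3
Reactants: 7 2-[(3R)-3-hydroxy-2-methylhex-5-en-3-yl]-5-methylphenol
Product: 8 (4R)-2,2-di-tert-butyl-7-methyl-4-(propan-2-yl)-4-(prop-2-en-1-yl)-4H-1,3,2-benzodioxasiline
Conditions: t-Bu2Si(OTf)2, 2,6-lutidine, CH2Cl2, 0 °C → rt
Reagents that add atoms: di-tert-butylsilyl bis(trifluoromethanesulfonate), CC(C)(C)[Si](OS(=O)(=O)C(F)(F)F)(OS(=O)(=O)C(F)(F)F)C(C)(C)C
Why: Silylene formation on a 1,3-diol-type pair (phenol first, then ring closure on the tertiary alcohol) under buffered conditions that avoid ionisation of the ortho-hydroxybenzylic alcohol; the six-membered dioxasiline is the temporary ring used in step 7.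

Step 4
Reactants: 8 (4R)-2,2-di-tert-butyl-7-methyl-4-(propan-2-yl)-4-(prop-2-en-1-yl)-4H-1,3,2-benzodioxasiline
Product: 10 2-[(4R)-2,2-di-tert-butyl-7-methyl-4-(propan-2-yl)-4H-1,3,2-benzodioxasilin-4-yl]acetaldehyde, via ozonide 9 (not isolated)
Conditions: O3, CH2Cl2, −78 °C (Sudan III end point); then Me2S, −78 °C → rt
Reagents that add atoms: ozone, [O-][O+]=O
Why: Ozonolysis with reductive work-up of the monosubstituted alkene, which reacts with ozone far faster than the silyloxy arene; no stereocentre is touched.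

Step 5
Reactants: 10 2-[(4R)-2,2-di-tert-butyl-7-methyl-4-(propan-2-yl)-4H-1,3,2-benzodioxasilin-4-yl]acetaldehyde
Product: 11 2-[(4R)-2,2-di-tert-butyl-7-methyl-4-(propan-2-yl)-4H-1,3,2-benzodioxasilin-4-yl]acetic acid
Conditions: NaClO2, NaH2PO4, 2-methyl-2-butene, t-BuOH/H2O, 0 °C → rt
Reagents that add atoms: sodium chlorite, [Na+].[O-]Cl=O
Why: Pinnick oxidation under buffered conditions; 2-methyl-2-butene scavenges hypochlorous acid so that the electron-rich arene is not chlorinated.

Step 6
Reactants: 11 2-[(4R)-2,2-di-tert-butyl-7-methyl-4-(propan-2-yl)-4H-1,3,2-benzodioxasilin-4-yl]acetic acid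
Product: 13 3-diazo-1-[(4R)-2,2-di-tert-butyl-7-methyl-4-(propan-2-yl)-4H-1,3,2-benzodioxasilin-4-yl]butan-2-one, via acid chloride 12 (not isolated)
Conditions: 1-chloro-N,N,2-trimethylprop-1-en-1-amine (Ghosez reagent), CH2Cl2, 0 °C; then CH3CHN2 (3 equiv), Et2O, −20 → 0 °C
Reagents that add atoms: diazoethane, CC=[N+]=[N-]
Why: Neutral formation of the acid chloride followed by Arndt–Eistert-type C-acylation of diazoethane, the standard entry to 2-diazo-3-ketones; a second equivalent of diazoethane takes up the HCl.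

Step 7
Reactants: 13 3-diazo-1-[(4R)-2,2-di-tert-butyl-7-methyl-4-(propan-2-yl)-4H-1,3,2-benzodioxasilin-4-yl]butan-2-one
Product: 15 (3R,8aR)-3,4-[(di-tert-butylsilanediyl)bis(oxy)]-6,8a-dimethyl-3-(propan-2-yl)-3,8a-dihydroazulen-1(2H)-one, via norcaradiene 14 (not isolated)
Conditions: Rh2(OAc)4 (1 mol %), CH2Cl2, 40 °C, slow addition of 13
Reagents that add atoms: none
Why: Rh(II) converts the diazoketone into an electrophilic acyl carbenoid that adds across the ipso–ortho bond (C3a–C8) of the arene to give norcaradiene 14, whose C3a–C8 σ bond opens by thermal 6π electrocyclisation so that the benzene ring is enlarged by the carbenoid carbon C8a to the cycloheptatriene of 15; this is the intramolecular Büchner reaction known for 1-diazo-4-arylbutan-2-ones and their α-methyl homologues, which give 3,4-dihydroazulen-1(2H)-ones. The cyclopentanone closes by attack of the carbenoid carbon on the ipso carbon (5-exo with respect to the arene π bond) and the cyclopropane by the concerted [2+1] closure onto the ortho CH, while the seven-membered ring is not closed but grows out of the six-membered one in the electrocyclic opening. The one new stereocentre that remains, quaternary C8a, is controlled by C3 through the silylene ring: O3 is held near the arene plane, so the CH2 tether and the isopropyl group sit on opposite faces and the carbenoid can only reach the face anti to the isopropyl group, which places the 8a-methyl trans to it and cis to O3. Site selectivity (C3a–C8, not C3a–C4) is secured because C4 is fully substituted and part of the dioxasiline ring. Chemoselectivity for arene addition over 1,2-hydride shift, insertion into the isopropyl C–H bond and oxonium ylide formation is expected from the electron-rich arene, the five-membered transition state, the carboxylate ligands on rhodium and the shielding of O3 by the tert-butyl groups.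

Step 8
Reactants: 15 (3R,8aR)-3,4-[(di-tert-butylsilanediyl)bis(oxy)]-6,8a-dimethyl-3-(propan-2-yl)-3,8a-dihydroazulen-1(2H)-one
Product: 17 (3R,3aR,8aR)-3-hydroxy-6,8a-dimethyl-3-(propan-2-yl)-2,3,3a,8a-tetrahydroazulene-1,4-dione, via fluorosilyl ether 16 (not isolated)
Conditions: HF·pyridine, pyridine, THF, 0 °C → rt
Reagents that add atoms: none
Why: Fluoride cleaves the enol Si–O bond first and the trienol ketonises at C3a, then the hindered tertiary fluorosilyl ether is cleaved; C3a is protonated from the face opposite the silyloxy and 8a-methyl groups and can equilibrate through the dienol, so the C3a–C4 bond should end cis to the C3 oxygen (hydrogen bond to C4=O) and anti to the isopropyl group (trans ring fusion).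

Step 9
Reactants: 17 (3R,3aR,8aR)-3-hydroxy-6,8a-dimethyl-3-(propan-2-yl)-2,3,3a,8a-tetrahydroazulene-1,4-dione
Product: 18 (1S,3R,3aR,8aR)-1,3-dihydroxy-6,8a-dimethyl-3-(propan-2-yl)-2,3,3a,8a-tetrahydroazulen-4(1H)-one
Conditions: Me4NBH(OAc)3, MeCN/AcOH, −30 → 0 °C
Reagents that add atoms: none
Why: Saksena–Evans hydroxyl-directed reduction: the C3 hydroxyl exchanges onto boron and delivers hydride to the same face of the C1 cyclopentanone, which gives the trans-1,3-diol (C1–OH trans to C3–OH and to the 8a-methyl); the C4 carbonyl, deactivated by conjugation with the diene, should react much more slowly with this weak hydride donor.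

Step 10
Reactants: 18 (1S,3R,3aR,8aR)-1,3-dihydroxy-6,8a-dimethyl-3-(propan-2-yl)-2,3,3a,8a-tetrahydroazulen-4(1H)-one
Product: 20 (1S,3R,3aR,8aR)-1,3-dihydroxy-6,8a-dimethyl-3-(propan-2-yl)-1,2,3,3a,8,8a-hexahydroazulen-4(5H)-one, via dilithium dienolate 19 (not isolated)
Conditions: Li (2.2 equiv), NH3(l)/THF, −78 °C, 10 min; then solid NH4Cl
Reagents that add atoms: none
Why: Dissolving-metal 1,6-reduction of the 2,4-dienone: protonation at the δ-carbon C8 gives the dienolate, and kinetic protonation at the α-carbon C5 gives the β,γ-unsaturated ketone with the C6=C7 bond (as in the Li/NH3 reduction of steroidal 4,6-dien-3-ones to 5-en-3-ones); no stereocentre is formed and C3a is not part of the dienolate.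

Step 11
Reactants: 20 (1S,3R,3aR,8aR)-1,3-dihydroxy-6,8a-dimethyl-3-(propan-2-yl)-1,2,3,3a,8,8a-hexahydroazulen-4(5H)-one
Product: 21 (1S,3R,3aR,8aR)-3-hydroxy-6,8a-dimethyl-4-oxo-3-(propan-2-yl)-1,2,3,3a,4,5,8,8a-octahydroazulen-1-yl acetate
Conditions: Ac2O, pyridine, DMAP (cat.), CH2Cl2, 0 °C
Reagents that add atoms: acetic anhydride, CC(=O)OC(C)=O
Why: Acylation of the only secondary hydroxyl; the tertiary C3–OH is inert under these conditions, and short contact at 0 °C is chosen so that the β,γ-double bond does not move into conjugation.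

Step 12
Reactants: 21 (1S,3R,3aR,8aR)-3-hydroxy-6,8a-dimethyl-4-oxo-3-(propan-2-yl)-1,2,3,3a,4,5,8,8a-octahydroazulen-1-yl acetate
Product: 22 (1S,3R,3aS,4S,8aR)-3,4-dihydroxy-6,8a-dimethyl-3-(propan-2-yl)-1,2,3,3a,4,5,8,8a-octahydroazulen-1-yl acetate
Conditions: Me4NBH(OAc)3, MeCN/AcOH, −30 → 0 °C
Reagents that add atoms: none
Why: Second Saksena–Evans directed reduction: the C3 hydroxyl, cis to C4 on the cyclopentane, delivers hydride through a six-membered transition state to the face of the C4 carbonyl on which it sits, so the new hydroxyl should be cis to H3a and trans to the 8a-methyl (4S); acetate and alkene are untouched.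

Step 13
Reactants: 22 (1S,3R,3aS,4S,8aR)-3,4-dihydroxy-6,8a-dimethyl-3-(propan-2-yl)-1,2,3,3a,4,5,8,8a-octahydroazulen-1-yl acetate; 23 4-methoxybenzoyl chloride
Product: 24 (1S,3R,3aS,4S,8aR)-1-(acetyloxy)-3-hydroxy-6,8a-dimethyl-3-(propan-2-yl)-1,2,3,3a,4,5,8,8a-octahydroazulen-4-yl 4-methoxybenzoate
Conditions: 23, DMAP, pyridine, CH2Cl2, 0 °C → rt
Reagents that add atoms: none
Why: DMAP-catalysed acylation of the secondary C4–OH; the tertiary C3–OH does not react, so no protection is needed.

## Compound list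

1 | 3-methylphenol (m-cresol) | Cc1cccc(O)c1 | starting material
2 | 2-methylpropanenitrile (isobutyronitrile) | CC(C)C#N | starting material
3 | 2-(1-imino-2-methylpropyl)-5-methylphenol (ketimine, boron-bound in the flask) | CC(C)C(=N)c1ccc(C)cc1O | intermediate
4 | 1-(2-hydroxy-4-methylphenyl)-2-methylpropan-1-one | CC(C)C(=O)c1ccc(C)cc1O | intermediate
5 | (3aS,7aS)-2-allyl-1,3-bis(4-bromobenzyl)-2-chlorooctahydro-1H-1,3,2-benzodiazasilole ((S,S)-Leighton allylsilane) | C=CC[Si]1(Cl)N(Cc2ccc(Br)cc2)[C@H]2CCCC[C@@H]2N1Cc1ccc(Br)cc1 | starting material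
6 | spirosilane adduct: phenol oxygen and (R)-carbinol oxygen of 7 bridged by the Si(diamine) unit | C=CC[C@]1(C(C)C)O[Si]2(Oc3cc(C)ccc13)N(Cc1ccc(Br)cc1)[C@H]1CCCC[C@@H]1N2Cc1ccc(Br)cc1 | intermediate
7 | 2-[(3R)-3-hydroxy-2-methylhex-5-en-3-yl]-5-methylphenol | C=CC[C@@](O)(C(C)C)c1ccc(C)cc1O | intermediate
8 | (4R)-2,2-di-tert-butyl-7-methyl-4-(propan-2-yl)-4-(prop-2-en-1-yl)-4H-1,3,2-benzodioxasiline | C=CC[C@]1(C(C)C)O[Si](C(C)(C)C)(C(C)(C)C)Oc2cc(C)ccc12 | intermediate
9 | secondary ozonide (1,2,4-trioxolane) of 8 | O1OC(C[C@]2(C(C)C)O[Si](C(C)(C)C)(C(C)(C)C)Oc3cc(C)ccc23)OC1 | intermediate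
10 | 2-[(4R)-2,2-di-tert-butyl-7-methyl-4-(propan-2-yl)-4H-1,3,2-benzodioxasilin-4-yl]acetaldehyde | O=CC[C@]1(C(C)C)O[Si](C(C)(C)C)(C(C)(C)C)Oc2cc(C)ccc12 | intermediate
11 | 2-[(4R)-2,2-di-tert-butyl-7-methyl-4-(propan-2-yl)-4H-1,3,2-benzodioxasilin-4-yl]acetic acid | OC(=O)C[C@]1(C(C)C)O[Si](C(C)(C)C)(C(C)(C)C)Oc2cc(C)ccc12 | intermediate
12 | 2-[(4R)-2,2-di-tert-butyl-7-methyl-4-(propan-2-yl)-4H-1,3,2-benzodioxasilin-4-yl]acetyl chloride | ClC(=O)C[C@]1(C(C)C)O[Si](C(C)(C)C)(C(C)(C)C)Oc2cc(C)ccc12 | intermediate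
13 | 3-diazo-1-[(4R)-2,2-di-tert-butyl-7-methyl-4-(propan-2-yl)-4H-1,3,2-benzodioxasilin-4-yl]butan-2-one | CC(=[N+]=[N-])C(=O)C[C@]1(C(C)C)O[Si](C(C)(C)C)(C(C)(C)C)Oc2cc(C)ccc12 | intermediate
14 | norcaradiene valence isomer of 15 (cyclopropane C3a–C8–C8a, diene C4=C5/C6=C7; 8a-methyl trans to the isopropyl group) | CC1=C[C@@H]2[C@@]3(C)C(=O)C[C@]4(C(C)C)O[Si](C(C)(C)C)(C(C)(C)C)OC(=C1)[C@@]243 | intermediate
15 | (3R,8aR)-3,4-[(di-tert-butylsilanediyl)bis(oxy)]-6,8a-dimethyl-3-(propan-2-yl)-3,8a-dihydroazulen-1(2H)-one (triene C3a=C4, C5=C6, C7=C8; 8a-methyl cis to O3, trans to isopropyl) | CC1=CC2=C3[C@](C(C)C)(CC(=O)[C@]3(C)C=C1)O[Si](C(C)(C)C)(C(C)(C)C)O2 | intermediate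
16 | (3R,3aR,8aR)-3-{[di-tert-butyl(fluoro)silyl]oxy}-6,8a-dimethyl-3-(propan-2-yl)-2,3,3a,8a-tetrahydroazulene-1,4-dione | O=C1C=C(C)C=C[C@@]2(C)C(=O)C[C@@](O[Si](F)(C(C)(C)C)C(C)(C)C)(C(C)C)[C@H]12 | intermediate
17 | (3R,3aR,8aR)-3-hydroxy-6,8a-dimethyl-3-(propan-2-yl)-2,3,3a,8a-tetrahydroazulene-1,4-dione (trans ring fusion, H3a anti to 8a-methyl) | O=C1C=C(C)C=C[C@@]2(C)C(=O)C[C@@](O)(C(C)C)[C@H]12 | intermediate
18 | (1S,3R,3aR,8aR)-1,3-dihydroxy-6,8a-dimethyl-3-(propan-2-yl)-2,3,3a,8a-tetrahydroazulen-4(1H)-one | O=C1C=C(C)C=C[C@@]2(C)[C@@H](O)C[C@@](O)(C(C)C)[C@H]12 | intermediate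
19 | dilithium salt: C4 dienolate (C4=C5, C6=C7) and C1 alkoxide of 20 | [Li+].[Li+].[O-]C1=CC(C)=CC[C@@]2(C)[C@@H]([O-])C[C@@](O)(C(C)C)[C@H]12 | intermediate
20 | (1S,3R,3aR,8aR)-1,3-dihydroxy-6,8a-dimethyl-3-(propan-2-yl)-1,2,3,3a,8,8a-hexahydroazulen-4(5H)-one | O=C1CC(C)=CC[C@@]2(C)[C@@H](O)C[C@@](O)(C(C)C)[C@H]12 | intermediate
21 | (1S,3R,3aR,8aR)-3-hydroxy-6,8a-dimethyl-4-oxo-3-(propan-2-yl)-1,2,3,3a,4,5,8,8a-octahydroazulen-1-yl acetate | O=C1CC(C)=CC[C@@]2(C)[C@@H](OC(C)=O)C[C@@](O)(C(C)C)[C@H]12 | intermediate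
22 | (1S,3R,3aS,4S,8aR)-3,4-dihydroxy-6,8a-dimethyl-3-(propan-2-yl)-1,2,3,3a,4,5,8,8a-octahydroazulen-1-yl acetate | O[C@H]1CC(C)=CC[C@@]2(C)[C@@H](OC(C)=O)C[C@@](O)(C(C)C)[C@H]12 | intermediate
23 | 4-methoxybenzoyl chloride | COc1ccc(C(Cl)=O)cc1 | starting material
24 | (1S,3R,3aS,4S,8aR)-1-(acetyloxy)-3-hydroxy-6,8a-dimethyl-3-(propan-2-yl)-1,2,3,3a,4,5,8,8a-octahydroazulen-4-yl 4-methoxybenzoate | COc1ccc(C(=O)O[C@H]2CC(C)=CC[C@@]3(C)[C@@H](OC(C)=O)C[C@@](O)(C(C)C)[C@H]23)cc1 | target

## Step count and risks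

Total step count: 13. Longest linear sequence: 13 steps (from 1; 2, 5 and 23 are bought).

Steps most likely to fail:

1. Step 7. The methyl-substituted carbenoid may be diverted before it adds to the arene, by 1,2-hydride shift from the methyl group to the enone or by insertion into the isopropyl C–H bond. The fallback sets out from acid 11 and moves the quaternary methyl group from the carbene to an enolate alkylation after the ring expansion. Acid chloride 12 is treated with diazomethane to give 1-diazo-3-[(4R)-2,2-di-tert-butyl-7-methyl-4-(propan-2-yl)-4H-1,3,2-benzodioxasilin-4-yl]propan-2-one F1, a terminal diazoketone of the class with the longest record in aromatic cycloaddition and without a β-hydrogen. Rh2(OAc)4 should convert it into the 8a-unsubstituted silylene-bridged trienone F2. LiHMDS (THF, −78 → 0 °C) removes the doubly allylic H8a, and methyl iodide should alkylate the extended enolate at C8a from the face opposite the isopropyl group. The route is rejoined at 15.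

2. Step 9. Chemoselectivity may be lost if the directed hydride is delivered to the dienone carbonyl C4 as well as to C1. The fallback sets out from 15, in which C4 is still masked as the cyclic silyl enol ether and C1 is the only carbonyl group. NaBH4 (MeOH/CH2Cl2, −20 °C) is expected to attack from the face opposite the isopropyl group, which the dioxasiline ring holds over one face of the cyclopentanone, giving the silylene-bridged alcohol F3 with the hydroxyl trans to the 8a-methyl. HF·pyridine then frees the C3 hydroxyl and the C4 ketone, and the route is rejoined at 18. Selectivity between the carbonyl groups is then secured by the order of events instead of by their reactivity.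

3. Step 2. Enantiofacial discrimination between the aryl and isopropyl groups may be insufficient, or allyl transfer to the hindered ketone too slow. The fallback sets out from 4 and replaces the phenol-directed stoichiometric reagent by catalyst control on a protected ketone. TBSCl/imidazole gives 1-{2-[(tert-butyldimethylsilyl)oxy]-4-methylphenyl}-2-methylpropan-1-one F4. Catalytic enantioselective allylboration with allyl-B(pin) and a chiral aminophenol or 3,3′-dibromo-BINOL catalyst should give (3R)-3-{2-[(tert-butyldimethylsilyl)oxy]-4-methylphenyl}-2-methylhex-5-en-3-ol F5. TBAF returns the route to 7, which can be enriched by recrystallisation if needed.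

Further compounds
F1 | step 7 | 1-diazo-3-[(4R)-2,2-di-tert-butyl-7-methyl-4-(propan-2-yl)-4H-1,3,2-benzodioxasilin-4-yl]propan-2-one | [N-]=[N+]=CC(=O)C[C@]1(C(C)C)O[Si](C(C)(C)C)(C(C)(C)C)Oc2cc(C)ccc12
F2 | step 7 | (3R,8aR)-3,4-[(di-tert-butylsilanediyl)bis(oxy)]-6-methyl-3-(propan-2-yl)-3,8a-dihydroazulen-1(2H)-one | CC1=CC2=C3[C@](C(C)C)(CC(=O)[C@@H]3C=C1)O[Si](C(C)(C)C)(C(C)(C)C)O2
F3 | step 9 | (1S,3R,8aR)-3,4-[(di-tert-butylsilanediyl)bis(oxy)]-6,8a-dimethyl-3-(propan-2-yl)-1,2,3,8a-tetrahydroazulen-1-ol | CC1=CC2=C3[C@](C(C)C)(C[C@H](O)[C@]3(C)C=C1)O[Si](C(C)(C)C)(C(C)(C)C)O2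
F4 | step 2 | 1-{2-[(tert-butyldimethylsilyl)oxy]-4-methylphenyl}-2-methylpropan-1-one | CC(C)C(=O)c1ccc(C)cc1O[Si](C)(C)C(C)(C)C
F5 | step 2 | (3R)-3-{2-[(tert-butyldimethylsilyl)oxy]-4-methylphenyl}-2-methylhex-5-en-3-ol | C=CC[C@@](O)(C(C)C)c1ccc(C)cc1O[Si](C)(C)C(C)(C)C
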